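Ring B is the para-phenylene that carries only the ring A ether oxygen at C1 and the benzylic CH2 of the B–C bridge at C4, with four unsubstituted ring CH. That pattern is what a 2-aryloxybuta-1,3-diene and a terminal ynone give on cycloaddition. One intramolecular [4+2] addition therefore forges two C–C bonds of ring B (as a cyclohexa-1,4-diene) and closes the 17-membered macrocycle at the same time; dehydrogenation then delivers the arene. The precursor is the open A–D–C chain (bibenzyl, then diaryl ether, all phenols as methyl ethers) with the dienyl ether on the ring A oxygen and a but-3-yn-2-one arm on ring C.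

Key step: step 11

Remark on the structures: the seco dienyl ether ynone and the cycloadduct map atom for atom onto the target (17 ring atoms counted through the para positions of ring B), so no structural correction was needed.
Remark on the order of events: the titanium methylidene that makes the dienyl ether also attacks ketones, aldehydes, terminal alkynes and free OH, and the dienyl aryl ether is acid-labile; the dienyl ether is therefore made while the ring C arm is a silylated 2-arylethanol, and the ynone is built afterwards under non-acidic conditions.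
Remark on stereochemistry: the target is achiral; the E/Z mixtures of the stilbene intermediates and the two racemic centres formed on the way are all erased later.

Step 1
Reactants: 1 3-hydroxy-4,5-dimethoxybenzaldehyde
Product: 2 3-(benzyloxy)-4,5-dimethoxybenzaldehyde
Conditions: BnBr, K2CO3, DMF, rt
Reagents that add atoms: benzyl bromide, BrCc1ccccc1
Why: Williamson ether synthesis; the benzyl ether blocks the ring A oxygen during the ring D etherification and is later lost in the same hydrogenation that saturates the stilbene, so no separate deprotection is needed.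

Step 2
Reactants: 2 3-(benzyloxy)-4,5-dimethoxybenzaldehyde; 3 (2-hydroxybenzyl)triphenylphosphonium bromide
Product: 5 2-[2-(3-benzyloxy-4,5-dimethoxyphenyl)ethenyl]phenol (E/Z mixture), via potassium phenoxide ylide 4 (not isolated)
Conditions: KOtBu (2.2 equiv), THF, 0 °C to rt; aq HCl work-up
Reagents that add atoms: none
Why: Wittig olefination of the phenoxide ylide, a standard entry to 2-hydroxystilbenes; the E/Z ratio is irrelevant because the double bond is hydrogenated in step 5.

Step 3
Reactants: 5 2-[2-(3-benzyloxy-4,5-dimethoxyphenyl)ethenyl]phenol; 6 2-fluoro-3,4-dimethoxybenzaldehyde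
Product: 7 2-{2-[2-(3-benzyloxy-4,5-dimethoxyphenyl)ethenyl]phenoxy}-3,4-dimethoxybenzaldehyde (E/Z mixture)
Conditions: K2CO3, DMF, 120 °C, Ar
Reagents that add atoms: none
Why: Nucleophilic aromatic substitution (SNAr) in which the only free phenoxide (ring D) displaces fluoride ortho to the formyl group, which stabilises the Meisenheimer intermediate.

Step 4
Reactants: 7 2-{2-[2-(3-benzyloxy-4,5-dimethoxyphenyl)ethenyl]phenoxy}-3,4-dimethoxybenzaldehyde
Product: 8 2-(2-{2-[2-(3-benzyloxy-4,5-dimethoxyphenyl)ethenyl]phenoxy}-3,4-dimethoxyphenyl)oxirane (racemic, E/Z mixture)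
Conditions: Me3SI, NaH, DMSO/THF, 0 °C to rt; used crude
Reagents that add atoms: trimethylsulfonium iodide, C[S+](C)C.[I-]
Why: Corey–Chaykovsky epoxidation of a non-enolisable aldehyde by the sulfonium ylide, the stilbene being inert; the new benzylic stereocentre forms as a racemate and is deleted in step 5.

Step 5
Reactants: 8 2-(2-{2-[2-(3-benzyloxy-4,5-dimethoxyphenyl)ethenyl]phenoxy}-3,4-dimethoxyphenyl)oxirane
Product: 9 5-(2-{2-[6-(2-hydroxyethyl)-2,3-dimethoxyphenoxy]phenyl}ethyl)-2,3-dimethoxyphenol
Conditions: H2 (1 atm), Pd/C (10%), EtOAc, rt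
Reagents that add atoms: none
Why: Heterogeneous hydrogenation and hydrogenolysis in one operation: Pd/C saturates the stilbene, cleaves the aryl benzyl ether and opens the aryl oxirane at its benzylic C–O bond (the usual regiochemistry for styrene oxides) to the 2-arylethanol, while aryl methyl and diaryl ethers are untouched.

Step 6
Reactants: 9 5-(2-{2-[6-(2-hydroxyethyl)-2,3-dimethoxyphenoxy]phenyl}ethyl)-2,3-dimethoxyphenol; 10 acryloyl chloride
Product: 12 2,3-dimethoxy-5-[2-(2-{2,3-dimethoxy-6-[2-(trimethylsilyloxy)ethyl]phenoxy}phenyl)ethyl]phenyl prop-2-enoate, via hydroxy aryl acrylate 11 (not isolated)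
Conditions: 10 (1.1 equiv), NaOH (1 M aq), Bu4NHSO4 (cat.), CH2Cl2, 0 °C; organic phase separated and dried; then TMSCl, Et3N, 0 °C; used crude
Reagents that add atoms: chlorotrimethylsilane, C[Si](C)(C)Cl
Why: Schotten–Baumann O-acylation under phase transfer acylates only the phenoxide (the neutral primary alcohol does not compete at 0 °C), and silylation of the dried solution then masks the alcohol as a base-labile TMS ether for the organotitanium step.

Step 7
Reactants: 12 2,3-dimethoxy-5-[2-(2-{2,3-dimethoxy-6-[2-(trimethylsilyloxy)ethyl]phenoxy}phenyl)ethyl]phenyl prop-2-enoate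
Product: 14 2-(2-{2-[2-(3-(buta-1,3-dien-2-yloxy)-4,5-dimethoxyphenyl)ethyl]phenoxy}-3,4-dimethoxyphenyl)ethanol, via silylated dienyl ether 13 (not isolated)
Conditions: Cp2Ti(μ-CH2)(μ-Cl)AlMe2 (Tebbe reagent), pyridine, THF/PhMe, −40 °C to rt; then K2CO3, MeOH, 0 °C; chromatography on Et3N-deactivated silica
Reagents that add atoms: Tebbe reagent Cp2Ti(μ-CH2)(μ-Cl)AlMe2 (written with separated charges), C[Al-](C)(Cl)C[Ti+](C1C=CC=C1)C1C=CC=C1
Why: Tebbe methylenation, which converts esters (aryl esters and enoates included) into enol ethers, turns the acrylate C=O into C=CH2 with no ketone, alkyne or free OH present to intercept the titanium methylidene; K2CO3/MeOH then removes the TMS group without harming the base-stable dienyl ether.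

Step 8
Reactants: 14 2-(2-{2-[2-(3-(buta-1,3-dien-2-yloxy)-4,5-dimethoxyphenyl)ethyl]phenoxy}-3,4-dimethoxyphenyl)ethanol
Product: 15 2-(2-{2-[2-(3-(buta-1,3-dien-2-yloxy)-4,5-dimethoxyphenyl)ethyl]phenoxy}-3,4-dimethoxyphenyl)acetaldehyde
Conditions: Dess–Martin periodinane, pyridine, CH2Cl2, 0 °C to rt; used crude
Reagents that add atoms: none
Why: Dess–Martin oxidation buffered with pyridine takes the primary alcohol to the arylacetaldehyde under non-acidic conditions that leave the electron-rich dienyl ether alone.

Step 9
Reactants: 15 2-(2-{2-[2-(3-(buta-1,3-dien-2-yloxy)-4,5-dimethoxyphenyl)ethyl]phenoxy}-3,4-dimethoxyphenyl)acetaldehyde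
Product: 16 1-(2-{2-[2-(3-(buta-1,3-dien-2-yloxy)-4,5-dimethoxyphenyl)ethyl]phenoxy}-3,4-dimethoxyphenyl)but-3-yn-2-ol (racemic)
Conditions: HC≡CMgBr, THF, −78 to −20 °C; pH 7 phosphate buffer
Reagents that add atoms: ethynylmagnesium bromide, C#C[Mg]Br
Why: Grignard 1,2-addition of the acetylide at low temperature outruns enolisation of the arylacetaldehyde; the carbinol centre forms racemic and is removed by the oxidation in step 10.

Step 10
Reactants: 16 1-(2-{2-[2-(3-(buta-1,3-dien-2-yloxy)-4,5-dimethoxyphenyl)ethyl]phenoxy}-3,4-dimethoxyphenyl)but-3-yn-2-ol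
Product: 17 1-(2-{2-[2-(3-(buta-1,3-dien-2-yloxy)-4,5-dimethoxyphenyl)ethyl]phenoxy}-3,4-dimethoxyphenyl)but-3-yn-2-one (seco dienyl ether ynone)
Conditions: Dess–Martin periodinane, pyridine, CH2Cl2, 0 °C; kept cold and dilute, used at once
Reagents that add atoms: none
Why: Dess–Martin oxidation of the propargylic alcohol gives the terminal ynone under buffered neutral conditions, the carbonyl being introduced only now, after the methylenation.

Step 11
Reactants: 17 seco dienyl ether ynone
Product: 18 macrocyclic cycloadduct: 17-membered ring in which ring B is a cyclohexa-1,4-diene, ArO–C1=C2H–C3H2–C4(acyl)=C5H–C6H2, carrying the ring A oxygen on C1 and the ketone carbon on C4; the ketone CH2 sits on ring C; four OMe groups retained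
Conditions: PhMe (degassed), BHT (cat.), 110 °C, syringe-pump addition to 1 mM final concentration, base-washed glassware
Reagents that add atoms: none
Why: Proposed new method: thermal, concerted normal-demand [4+2] cycloaddition in which the HOMO of the 2-aryloxydiene (largest coefficient at C1, the CH2 β to oxygen) meets the LUMO of the ynone (largest coefficient at the terminal alkyne carbon), so that C1 bonds to the alkyne CH and C4 to the acyl-bearing carbon, making both new C–C bonds of ring B. The closest known chemistry is the intermolecular Diels–Alder reaction of 2-alkoxy- and 2-silyloxybutadienes with butynone or propiolates, whose cyclohexa-1,4-diene adducts are dehydrogenated to para-substituted aryl ethers, together with macrocyclising intramolecular Diels–Alder reactions over long tethers; the combination on an aryloxydiene and ynone joined by a 13-atom tether is untested. The cyclohexa-1,4-diene ring is closed by the cycloaddition itself, and the 17-membered ring is closed in the same event as the bridging ring of a type 2 intramolecular Diels–Alder reaction, the tether running from diene C2 through the ring A oxygen round to the ketone carbon on the dienophile. No stereocentre is created. Two selectivities are needed: para over meta orientation, secured by the matched polarisation of the oxygen-donor diene and the acceptor-substituted alkyne, and ring closure over oligomerisation, secured by slow addition at high dilution and by the fact that a non-planar cyclohexadiene, not a flat bridged arene, is what forms in the strain-sensitive event.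

Step 12
Reactants: 18 macrocyclic cycloadduct
Product: 19 macrocyclic aryl ketone: ring B now a para-phenylene, with C=O on the bridge carbon attached to ring B and CH2 on ring C
Conditions: DDQ (1.1 equiv), CH2Cl2, 0 °C to rt
Reagents that add atoms: none
Why: DDQ dehydrogenation, in which hydride abstraction from a doubly allylic CH2 of the cyclohexa-1,4-diene and proton loss aromatise ring B far faster than DDQ attacks the benzylic positions of the methoxyarenes.

Step 13
Reactants: 19 macrocyclic aryl ketone
Product: 20 tetra-O-methyl ether of the target (ring A 4,5-dimethoxy, ring C 3,4-dimethoxy, B–C bridge CH2CH2)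
Conditions: Et3SiH (5 equiv), CF3CO2H/CH2Cl2, 0 °C to rt
Reagents that add atoms: none
Why: Ionic hydrogenation (Kursanov–Parnes reduction), in which protonation of the aryl ketone and two hydride transfers from Et3SiH through the benzylic cation stabilised by the para aryloxy group of ring B convert C=O into CH2, with aryl ethers inert.

Step 14
Reactants: 20 tetra-O-methyl ether of the target
Product: 21 CNP0114693.0 (target; achiral tetraphenol macrocycle)
Conditions: BBr3 (10 equiv), CH2Cl2, −78 °C to rt; then MeOH, H2O
Reagents that add atoms: none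
Why: Lewis-acid ether cleavage, in which BBr3 demethylates the four aryl methyl ethers by bromide attack on the O-methyl groups of the borane adducts, whereas the two diaryl ether bonds cannot be cleaved in this way.

Compound list
1 | 3-hydroxy-4,5-dimethoxybenzaldehyde | COc1cc(C=O)cc(O)c1OC | starting material
2 | 3-(benzyloxy)-4,5-dimethoxybenzaldehyde | COc1cc(C=O)cc(OCc2ccccc2)c1OC | intermediate
3 | (2-hydroxybenzyl)triphenylphosphonium bromide | [Br-].Oc1ccccc1C[P+](c1ccccc1)(c1ccccc1)c1ccccc1 | starting material
4 | potassium 2-[(triphenylphosphoranylidene)methyl]phenolate (phenoxide ylide, not isolated) | [K+].[O-]c1ccccc1C=P(c1ccccc1)(c1ccccc1)c1ccccc1 | intermediate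
5 | 2-[2-(3-benzyloxy-4,5-dimethoxyphenyl)ethenyl]phenol, E/Z mixture | COc1cc(C=Cc2ccccc2O)cc(OCc2ccccc2)c1OC | intermediate
6 | 2-fluoro-3,4-dimethoxybenzaldehyde | COc1ccc(C=O)c(F)c1OC | starting material
7 | 2-{2-[2-(3-benzyloxy-4,5-dimethoxyphenyl)ethenyl]phenoxy}-3,4-dimethoxybenzaldehyde, E/Z mixture | COc1cc(C=Cc2ccccc2Oc2c(C=O)ccc(OC)c2OC)cc(OCc2ccccc2)c1OC | intermediate
8 | 2-(2-{2-[2-(3-benzyloxy-4,5-dimethoxyphenyl)ethenyl]phenoxy}-3,4-dimethoxyphenyl)oxirane, racemic, E/Z mixture | COc1cc(C=Cc2ccccc2Oc2c(C3CO3)ccc(OC)c2OC)cc(OCc2ccccc2)c1OC | intermediate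
9 | 5-(2-{2-[6-(2-hydroxyethyl)-2,3-dimethoxyphenoxy]phenyl}ethyl)-2,3-dimethoxyphenol | COc1cc(CCc2ccccc2Oc2c(CCO)ccc(OC)c2OC)cc(O)c1OC | intermediate
10 | acryloyl chloride | C=CC(=O)Cl | starting material
11 | 5-(2-{2-[6-(2-hydroxyethyl)-2,3-dimethoxyphenoxy]phenyl}ethyl)-2,3-dimethoxyphenyl prop-2-enoate (not isolated) | C=CC(=O)Oc1cc(CCc2ccccc2Oc2c(CCO)ccc(OC)c2OC)cc(OC)c1OC | intermediate
12 | 2,3-dimethoxy-5-[2-(2-{2,3-dimethoxy-6-[2-(trimethylsilyloxy)ethyl]phenoxy}phenyl)ethyl]phenyl prop-2-enoate | C=CC(=O)Oc1cc(CCc2ccccc2Oc2c(CCO[Si](C)(C)C)ccc(OC)c2OC)cc(OC)c1OC | intermediate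
13 | [2-(2-{2-[2-(3-(buta-1,3-dien-2-yloxy)-4,5-dimethoxyphenyl)ethyl]phenoxy}-3,4-dimethoxyphenyl)ethoxy]trimethylsilane (not isolated) | C=CC(=C)Oc1cc(CCc2ccccc2Oc2c(CCO[Si](C)(C)C)ccc(OC)c2OC)cc(OC)c1OC | intermediate
14 | 2-(2-{2-[2-(3-(buta-1,3-dien-2-yloxy)-4,5-dimethoxyphenyl)ethyl]phenoxy}-3,4-dimethoxyphenyl)ethanol | C=CC(=C)Oc1cc(CCc2ccccc2Oc2c(CCO)ccc(OC)c2OC)cc(OC)c1OC | intermediate
15 | 2-(2-{2-[2-(3-(buta-1,3-dien-2-yloxy)-4,5-dimethoxyphenyl)ethyl]phenoxy}-3,4-dimethoxyphenyl)acetaldehyde | C=CC(=C)Oc1cc(CCc2ccccc2Oc2c(CC=O)ccc(OC)c2OC)cc(OC)c1OC | intermediate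
16 | 1-(2-{2-[2-(3-(buta-1,3-dien-2-yloxy)-4,5-dimethoxyphenyl)ethyl]phenoxy}-3,4-dimethoxyphenyl)but-3-yn-2-ol, racemic | C=CC(=C)Oc1cc(CCc2ccccc2Oc2c(CC(O)C#C)ccc(OC)c2OC)cc(OC)c1OC | intermediate
17 | 1-(2-{2-[2-(3-(buta-1,3-dien-2-yloxy)-4,5-dimethoxyphenyl)ethyl]phenoxy}-3,4-dimethoxyphenyl)but-3-yn-2-one (seco dienyl ether ynone) | C=CC(=C)Oc1cc(CCc2ccccc2Oc2c(CC(=O)C#C)ccc(OC)c2OC)cc(OC)c1OC | intermediate
18 | macrocyclic cycloadduct with ring B as 1-aryloxy-4-acylcyclohexa-1,4-diene | O=C1Cc2ccc(OC)c(OC)c2Oc2ccccc2CCc2cc(OC)c(OC)c(c2)OC2=CCC1=CC2 | intermediate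
19 | macrocyclic aryl ketone with aromatic ring B | O=C1Cc2ccc(OC)c(OC)c2Oc2ccccc2CCc2cc(OC)c(OC)c(c2)Oc2ccc1cc2 | intermediate
20 | tetra-O-methyl ether of the target | COc1cc2cc(c1OC)Oc1ccc(cc1)CCc1ccc(OC)c(OC)c1Oc1ccccc1CC2 | intermediate
21 | CNP0114693.0 | Oc1cc2cc(c1O)Oc1ccc(cc1)CCc1ccc(O)c(O)c1Oc1ccccc1CC2 | target

Total step count: 14. Longest linear sequence: 14 steps (1 to 21); compounds 3, 6 and 10 are bought and used directly.

Steps most likely to fail

Step 11. The cycloaddition may lose to oligomerisation at the concentrations that give a workable rate, may take the meta orientation, or the ynone may decompose before it cyclises. The fallback brings ring B in as a preformed para-disubstituted arene and closes the macrocycle by an intramolecular Wittig reaction, the established route to bis(bibenzyl) macrocycles. It sets out from aldehyde 7. NaBH4 in MeOH/THF at 0 °C should give (2-{2-[2-(3-benzyloxy-4,5-dimethoxyphenyl)ethenyl]phenoxy}-3,4-dimethoxyphenyl)methanol F1. H2 over Pd/C in EtOAc should saturate the stilbene and remove the benzyl group to give 5-(2-{2-[6-(hydroxymethyl)-2,3-dimethoxyphenoxy]phenyl}ethyl)-2,3-dimethoxyphenol F2. SNAr of this phenol on 4-fluorobenzaldehyde (K2CO3, DMF, 110 °C) should install ring B as 4-[5-(2-{2-[6-(hydroxymethyl)-2,3-dimethoxyphenoxy]phenyl}ethyl)-2,3-dimethoxyphenoxy]benzaldehyde F3. PPh3·HBr in MeCN at reflux should convert the electron-rich benzylic alcohol into the benzylic triphenylphosphonium bromide F4. NaOMe in CH2Cl2 at high dilution should close the ring to the macrocyclic stilbene F5 (E/Z mixture). H2 over Pd/C should then give the tetramethyl ether 20, where the route is rejoined before step 14.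

Step 7. The methylenation may fail through polymerisation of the aryl acrylate or of the diene, acyl–oxygen cleavage of the activated aryl ester by the organometallic, or hydrolysis of the dienyl ether while titanium and aluminium residues are removed. The fallback transfers the dienyl group to oxygen as a whole. It sets out from phenol 9, which is treated with the known buta-1,3-dien-2-ylboronic acid pinacol ester, Cu(OAc)2, pyridine and 4 Å molecular sieves in CH2Cl2 under air at rt (Chan–Lam O-alkenylation, in which the phenol is expected to react in preference to the primary alcohol). This should give the dienyl ether alcohol 14 directly, where the route is rejoined before step 8; no new compound is made (F0).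

Step 3. The substitution may stall because the fluorine is flanked by a methoxy group and deactivated by the para methoxy donor, so that the hindered phenoxide adds slowly or the stilbene degrades at the temperature needed. The fallback makes the diaryl ether bond by copper catalysis. It sets out from phenol 5, which is coupled with 2-bromo-3,4-dimethoxybenzaldehyde using CuI, picolinic acid and K3PO4 in DMSO at 90 °C (Ullmann ether synthesis, assisted by the ortho formyl group). This should give aldehyde 7 directly, where the route is rejoined before step 4; no new compound is made (F0).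

Further compounds
F1 | step 11 | (2-{2-[2-(3-benzyloxy-4,5-dimethoxyphenyl)ethenyl]phenoxy}-3,4-dimethoxyphenyl)methanol, E/Z mixture | COc1cc(C=Cc2ccccc2Oc2c(CO)ccc(OC)c2OC)cc(OCc2ccccc2)c1OC
F2 | step 11 | 5-(2-{2-[6-(hydroxymethyl)-2,3-dimethoxyphenoxy]phenyl}ethyl)-2,3-dimethoxyphenol | COc1cc(CCc2ccccc2Oc2c(CO)ccc(OC)c2OC)cc(O)c1OC
F3 | step 11 | 4-[5-(2-{2-[6-(hydroxymethyl)-2,3-dimethoxyphenoxy]phenyl}ethyl)-2,3-dimethoxyphenoxy]benzaldehyde | COc1cc(CCc2ccccc2Oc2c(CO)ccc(OC)c2OC)cc(Oc2ccc(C=O)cc2)c1OC
F4 | step 11 | {2-[2-(2-{3-(4-formylphenoxy)-4,5-dimethoxyphenyl}ethyl)phenoxy]-3,4-dimethoxybenzyl}triphenylphosphonium bromide | [Br-].COc1cc(CCc2ccccc2Oc2c(C[P+](c3ccccc3)(c3ccccc3)c3ccccc3)ccc(OC)c2OC)cc(Oc2ccc(C=O)cc2)c1OC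
F5 | step 11 | macrocyclic stilbene (B–C bridge CH=CH, tetramethyl ether), E/Z mixture | COc1cc2cc(c1OC)Oc1ccc(cc1)C=Cc1ccc(OC)c(OC)c1Oc1ccccc1CC2
F0 | step 7 | none | none
F0 | step 3 | none | none
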